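**Strategy.** Numbering the 14-membered ring from the isopropyl-bearing carbon (C1) through the lactone carbinol carbon (C2) to the acetoxy carbon (C14), the C14–O/C13H2/C12(OH)(CH3) array is a masked aldol next to the C10=C11 alkene. The macrocycle is closed between C13 and C14 by an intramolecular nitrile oxide cycloaddition. A nitrile oxide at C14 adds to the terminal C12=C13 bond of a 2-methyl-1,3-diene, forming C13–C14 and C12–O at once and closing the 14-membered ring as an isoxazoline-bridged bicycle. The precursor is an acyclic aldoxime carrying the finished butenolide, the C6 ketone and the diene. The isoxazoline N–O bond, absent from the target, is cleaved afterwards and the C14 ketone reduced 1,3-anti.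

Key step: step 15

Remark: further ring locants used below are C3=C4 (butenolide alkene), C18 (lactone carbonyl on C4), C6 (ketone), C8 (methyl-bearing CH), C10=C11 (E-alkene), C12 (tertiary carbinol); the carbinol centres made in steps 5 and 10 are left uncontrolled because steps 6 and 11 destroy them; C8 comes from 9, C1 and C2 from step 2, C12 from step 15, C14 from step 17.

Step 1
Reactants: 1 (S)-4-benzyl-1,3-oxazolidin-2-one; 2 3-methylbutanoyl chloride
Product: 3 (S)-4-benzyl-3-(3-methylbutanoyl)-1,3-oxazolidin-2-one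
Conditions: Et3N, DMAP (cat.), CH2Cl2, 0 °C to rt
Reagents that add atoms: none
Why: N-acylation of the oxazolidinone by the acid chloride under DMAP catalysis attaches the chiral auxiliary without forming a stereocentre.

Step 2
Reactants: 3 (S)-4-benzyl-3-(3-methylbutanoyl)-1,3-oxazolidin-2-one; 4 acrolein
Product: 6 (S)-4-benzyl-3-[(2S,3R)-3-hydroxy-2-(propan-2-yl)pent-4-enoyl]-1,3-oxazolidin-2-one, via Z-boron enolate 5 (not isolated)
Conditions: Bu2BOTf, Et3N, CH2Cl2, 0 °C; then 4, −78 °C to 0 °C; then pH 7 buffer, MeOH, H2O2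
Reagents that add atoms: none
Why: Evans syn aldol reaction, in which the Z-dibutylboron enolate adds to acrolein through a closed chair transition state on the enolate face away from the benzyl group, setting C1 and C2 (syn, 2S,3R in the adduct).

Step 3
Reactants: 6 aldol adduct
Product: 7 (2R,3R)-2-(propan-2-yl)pent-4-ene-1,3-diol
Conditions: LiBH4, MeOH (1 equiv), THF, 0 °C
Reagents that add atoms: none
Why: Reductive cleavage of the N-acyl oxazolidinone by LiBH4 gives the primary alcohol (future C14) and releases the auxiliary without touching the two stereocentres or the vinyl group.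

Step 4
Reactants: 7 diol
Product: 8 (3R,4R)-4-({[tert-butyl(dimethyl)silyl]oxy}methyl)-5-methylhex-1-en-3-ol
Conditions: TBSCl (1.05 equiv), imidazole, CH2Cl2, 0 °C
Reagents that add atoms: tert-butyldimethylsilyl chloride, CC(C)(C)[Si](C)(C)Cl
Why: Sterically controlled silylation takes the primary hydroxyl and leaves the hindered secondary allylic C2 hydroxyl free for the esterification.

Step 5
Reactants: 9 (S)-citronellal; 10 2-(bromomethyl)acrylic acid
Product: 11 (6S)-4-hydroxy-6,10-dimethyl-2-methylideneundec-9-enoic acid (both C4 epimers)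
Conditions: In powder, THF/H2O (1:1), rt; work-up at pH 4
Reagents that add atoms: none
Why: Indium-mediated Barbier allylation in water forms the C5–C6 bond and gives the 2-methylene acid directly, the new carbinol centre being irrelevant because it is oxidised in step 6.

Step 6
Reactants: 11 hydroxy acid
Product: 12 (6S)-6,10-dimethyl-2-methylidene-4-oxoundec-9-enoic acid
Conditions: Dess–Martin periodinane, CH2Cl2, 0 °C to rt
Reagents that add atoms: none
Why: Dess–Martin oxidation gives the C6 ketone under non-basic conditions, which should keep the 2-methylene double bond out of conjugation with the new ketone.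

Step 7
Reactants: 8 silyl ether alcohol; 12 keto acid
Product: 13 (3R,4R)-4-({[tert-butyl(dimethyl)silyl]oxy}methyl)-5-methylhex-1-en-3-yl (6S)-6,10-dimethyl-2-methylidene-4-oxoundec-9-enoate
Conditions: EDC·HCl, DMAP (0.1 equiv), CH2Cl2, 0 °C to rt
Reagents that add atoms: none
Why: Steglich-type carbodiimide esterification acylates the C2 hydroxyl with retention, γ-keto acids being esterified normally under these conditions.

Step 8
Reactants: 13 ester
Product: 14 (5R)-5-[(2R)-1-{[tert-butyl(dimethyl)silyl]oxy}-3-methylbutan-2-yl]-3-[(4S)-4,8-dimethyl-2-oxonon-7-en-1-yl]furan-2(5H)-one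
Conditions: second-generation Grubbs catalyst (5 mol%), toluene (5 mM), 80 °C
Reagents that add atoms: none
Why: Ring-closing metathesis between the vinyl group on C2 and the acrylate methylene forms the five-membered butenolide (C3=C4) with loss of ethene, the trisubstituted prenyl-type alkene being too hindered to compete.

Step 9
Reactants: 14 butenolide
Product: 16 (4S)-7-{(5R)-5-[(2R)-1-{[tert-butyl(dimethyl)silyl]oxy}-3-methylbutan-2-yl]-2-oxo-2,5-dihydrofuran-3-yl}-4-methyl-6-oxoheptanal, via secondary ozonide 15 (not isolated)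
Conditions: O3, CH2Cl2, −78 °C (Sudan red 7B end point); then PPh3, −78 °C to rt
Reagents that add atoms: ozone, [O-][O+]=O
Why: Ozonolysis with reductive work-up cleaves the electron-rich trisubstituted alkene much faster than the electron-poor butenolide alkene and gives the C11 aldehyde.

Step 10
Reactants: 16 aldehyde; 17 2-bromopropene
Product: 18 (5R)-5-[(2R)-1-{[tert-butyl(dimethyl)silyl]oxy}-3-methylbutan-2-yl]-3-[(4S)-7-hydroxy-4,8-dimethyl-2-oxonon-8-en-1-yl]furan-2(5H)-one (both C11 epimers)
Conditions: CrCl2 (4 equiv), NiCl2 (1 mol%), DMF, rt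
Reagents that add atoms: none
Why: Nozaki–Hiyama–Kishi addition of the isopropenyl group is selective for the aldehyde over the C6 ketone and the lactone, and the C11 carbinol centre needs no control because step 11 removes it.

Step 11
Reactants: 18 allylic alcohol
Product: 19 (5R)-5-[(2R)-1-{[tert-butyl(dimethyl)silyl]oxy}-3-methylbutan-2-yl]-3-[(4S,6E)-4,8-dimethyl-2-oxonona-6,8-dien-1-yl]furan-2(5H)-one
Conditions: Burgess reagent, toluene, 60 °C
Reagents that add atoms: none
Why: Burgess dehydration, a thermal syn elimination, can only remove a C10 hydrogen because C12 carries none, and should give the conjugated E-diene from both epimers.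

Step 12
Reactants: 19 diene silyl ether
Product: 20 (5R)-5-[(2R)-1-hydroxy-3-methylbutan-2-yl]-3-[(4S,6E)-4,8-dimethyl-2-oxonona-6,8-dien-1-yl]furan-2(5H)-one
Conditions: HF·pyridine, pyridine, THF, 0 °C to rt
Reagents that add atoms: none
Why: Buffered fluoride desilylation frees the C14 hydroxyl without isomerising the β,γ-unsaturated ketone or the diene.

Step 13
Reactants: 20 primary alcohol
Product: 21 (2S)-2-{(2R)-4-[(4S,6E)-4,8-dimethyl-2-oxonona-6,8-dien-1-yl]-5-oxo-2,5-dihydrofuran-2-yl}-3-methylbutanal
Conditions: Dess–Martin periodinane, pyridine, CH2Cl2, 0 °C; used crude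
Reagents that add atoms: none
Why: Dess–Martin oxidation gives the α-branched C14 aldehyde under near-neutral conditions that should avoid epimerisation at C1 and β-elimination of the lactone oxygen.

Step 14
Reactants: 21 aldehyde
Product: 22 (1E,2R)-2-{(2R)-4-[(4S,6E)-4,8-dimethyl-2-oxonona-6,8-dien-1-yl]-5-oxo-2,5-dihydrofuran-2-yl}-3-methylbutanal oxime
Conditions: NH2OH·HCl (1.05 equiv), NaOAc, MeOH, 0 °C
Reagents that add atoms: hydroxylamine hydrochloride, Cl.NO
Why: Oxime condensation is much faster at the aldehyde than at the C6 ketone, which is flanked by two β-branched methylene groups, so one equivalent of hydroxylamine at 0 °C should give the aldoxime selectively.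

Step 15
Reactants: 22 aldoxime
Product: 25 isoxazoline-bridged macrocycle (C14=N–O–C12; 1R,2R,8S,12S,10E), via hydroximoyl chloride 23 (not isolated), via nitrile oxide 24 (not isolated)
Conditions: NCS, DMF, 0 °C to rt; then CH2Cl2 (1 mM), Et3N by syringe pump over 12 h, rt
Reagents that add atoms: none
Why: NCS converts the aldoxime into hydroximoyl chloride 23 and slow addition of Et3N releases nitrile oxide 24, which undergoes a concerted 1,3-dipolar cycloaddition with the terminal C12=C13 bond of the diene, its carbon (C14) bonding to C13 and its oxygen to C12. The closest known reaction type is the macrocyclic intramolecular nitrile oxide–olefin cycloaddition used as a masked aldol macrocyclisation for 12- to 16-membered rings. The 14-membered carbocycle is closed by the C13–C14 bond in the bridged mode (both alkene carbons end up inside the new ring), and the 4,5-dihydroisoxazole ring is closed by the C12–O bond in the same event. The new C12 stereocentre is controlled by the π-face of the s-trans diene that is attacked: with C1–H in the plane of the forming heterocycle on the C13 side (least allylic strain), the tether leaving C1 through C2 lies on one face and the isopropyl group on the other, and bonding of C11 on the tether face, which should strain the bridged macrocycle least, corresponds to 12S. The step needs chemoselectivity for the 1,1-disubstituted terminal alkene (the 1,2-disubstituted C10=C11 bond and the electron-poor trisubstituted butenolide alkene react much more slowly, and addition to the butenolide would need a bridgehead C=N bond), regioselectivity (oxygen to the more substituted, vinyl-bearing C12, the intrinsic preference of 1,1-disubstituted alkenes) and ring closure over furoxan dimerisation (high dilution, slow base addition). The facial preference is the least secure element, so any 12R epimer is to be separated by chromatography at this stage.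

Step 16
Reactants: 25 isoxazoline-bridged macrocycle
Product: 26 (1S,2R,8S,12S,10E)-12-hydroxy-6,14-dioxocembra-3,10-dien-18,2-olide (β-hydroxy ketone)
Conditions: Mo(CO)6, MeCN/H2O (15:1), 80 °C; used at once
Reagents that add atoms: water, O
Why: Reductive N–O cleavage by Mo(CO)6 in wet acetonitrile, with loss of the nitrogen as ammonia, unmasks the aldol (C12 tertiary alcohol, C14 ketone) without reducing the alkenes, the butenolide or the C6 ketone, and the product is reduced immediately to limit β-elimination of the lactone oxygen.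

Step 17
Reactants: 26 β-hydroxy ketone
Product: 27 (1R,2R,8S,12S,14S,10E)-12,14-dihydroxy-6-oxocembra-3,10-dien-18,2-olide
Conditions: Me4NBH(OAc)3, MeCN/AcOH (1:1), −30 °C
Reagents that add atoms: none
Why: Evans–Saksena reduction, in which the C12 hydroxyl binds the triacetoxyborohydride and delivers hydride intramolecularly through a chair transition state, should give the 1,3-anti diol (14S) while the undirected C6 ketone is left alone.

Step 18
Reactants: 27 diol
Product: 28 (1R,2R,8S,12S,14S,10E)-14-acetoxy-12-hydroxy-6-oxocembra-3,10-dien-18,2-olide (CNP0200490.2)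
Conditions: Ac2O, pyridine, DMAP (cat.), CH2Cl2, 0 °C
Reagents that add atoms: acetic anhydride, CC(=O)OC(C)=O
Why: Acylation takes place only at the secondary C14 hydroxyl because the tertiary C12 hydroxyl is inert under these conditions, which completes the target.

**Compound list**

1 | (S)-4-benzyl-1,3-oxazolidin-2-one | O=C1N[C@@H](Cc2ccccc2)CO1 | starting material
2 | 3-methylbutanoyl chloride | CC(C)CC(Cl)=O | starting material
3 | (S)-4-benzyl-3-(3-methylbutanoyl)-1,3-oxazolidin-2-one | CC(C)CC(=O)N1[C@@H](Cc2ccccc2)COC1=O | intermediate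
4 | acrolein (prop-2-enal) | C=CC=O | starting material
5 | Z-dibutylboron enolate of 3 | CC(C)/C=C(\OB(CCCC)CCCC)N1[C@@H](Cc2ccccc2)COC1=O | intermediate
6 | (S)-4-benzyl-3-[(2S,3R)-3-hydroxy-2-(propan-2-yl)pent-4-enoyl]-1,3-oxazolidin-2-one | CC(C)[C@@H]([C@H](O)C=C)C(=O)N1[C@@H](Cc2ccccc2)COC1=O | intermediate
7 | (2R,3R)-2-(propan-2-yl)pent-4-ene-1,3-diol | OC[C@@H](C(C)C)[C@H](O)C=C | intermediate
8 | (3R,4R)-4-({[tert-butyl(dimethyl)silyl]oxy}methyl)-5-methylhex-1-en-3-ol | CC(C)(C)[Si](C)(C)OC[C@@H](C(C)C)[C@H](O)C=C | intermediate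
9 | (S)-citronellal, (3S)-3,7-dimethyloct-6-enal | C[C@@H](CCC=C(C)C)CC=O | starting material
10 | 2-(bromomethyl)acrylic acid | OC(=O)C(=C)CBr | starting material
11 | (6S)-4-hydroxy-6,10-dimethyl-2-methylideneundec-9-enoic acid (both C4 epimers) | OC(=O)C(=C)CC(O)C[C@@H](C)CCC=C(C)C | intermediate
12 | (6S)-6,10-dimethyl-2-methylidene-4-oxoundec-9-enoic acid | OC(=O)C(=C)CC(=O)C[C@@H](C)CCC=C(C)C | intermediate
13 | (3R,4R)-4-({[tert-butyl(dimethyl)silyl]oxy}methyl)-5-methylhex-1-en-3-yl (6S)-6,10-dimethyl-2-methylidene-4-oxoundec-9-enoate | CC(C)(C)[Si](C)(C)OC[C@@H](C(C)C)[C@@H](C=C)OC(=O)C(=C)CC(=O)C[C@@H](C)CCC=C(C)C | intermediate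
14 | (5R)-5-[(2R)-1-{[tert-butyl(dimethyl)silyl]oxy}-3-methylbutan-2-yl]-3-[(4S)-4,8-dimethyl-2-oxonon-7-en-1-yl]furan-2(5H)-one | CC(C)(C)[Si](C)(C)OC[C@@H](C(C)C)[C@H]1C=C(CC(=O)C[C@@H](C)CCC=C(C)C)C(=O)O1 | intermediate
15 | secondary ozonide (3,3-dimethyl-1,2,4-trioxolane) of 14 at its trisubstituted alkene | CC(C)(C)[Si](C)(C)OC[C@@H](C(C)C)[C@H]1C=C(CC(=O)C[C@@H](C)CCC2OOC(C)(C)O2)C(=O)O1 | intermediate
16 | (4S)-7-{(5R)-5-[(2R)-1-{[tert-butyl(dimethyl)silyl]oxy}-3-methylbutan-2-yl]-2-oxo-2,5-dihydrofuran-3-yl}-4-methyl-6-oxoheptanal | CC(C)(C)[Si](C)(C)OC[C@@H](C(C)C)[C@H]1C=C(CC(=O)C[C@@H](C)CCC=O)C(=O)O1 | intermediate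
17 | 2-bromopropene | CC(Br)=C | starting material
18 | (5R)-5-[(2R)-1-{[tert-butyl(dimethyl)silyl]oxy}-3-methylbutan-2-yl]-3-[(4S)-7-hydroxy-4,8-dimethyl-2-oxonon-8-en-1-yl]furan-2(5H)-one (both C11 epimers) | CC(C)(C)[Si](C)(C)OC[C@@H](C(C)C)[C@H]1C=C(CC(=O)C[C@@H](C)CCC(O)C(C)=C)C(=O)O1 | intermediate
19 | (5R)-5-[(2R)-1-{[tert-butyl(dimethyl)silyl]oxy}-3-methylbutan-2-yl]-3-[(4S,6E)-4,8-dimethyl-2-oxonona-6,8-dien-1-yl]furan-2(5H)-one | CC(C)(C)[Si](C)(C)OC[C@@H](C(C)C)[C@H]1C=C(CC(=O)C[C@@H](C)C/C=C/C(C)=C)C(=O)O1 | intermediate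
20 | (5R)-5-[(2R)-1-hydroxy-3-methylbutan-2-yl]-3-[(4S,6E)-4,8-dimethyl-2-oxonona-6,8-dien-1-yl]furan-2(5H)-one | OC[C@@H](C(C)C)[C@H]1C=C(CC(=O)C[C@@H](C)C/C=C/C(C)=C)C(=O)O1 | intermediate
21 | (2S)-2-{(2R)-4-[(4S,6E)-4,8-dimethyl-2-oxonona-6,8-dien-1-yl]-5-oxo-2,5-dihydrofuran-2-yl}-3-methylbutanal | O=C[C@@H](C(C)C)[C@H]1C=C(CC(=O)C[C@@H](C)C/C=C/C(C)=C)C(=O)O1 | intermediate
22 | (E)-oxime of 21 (2R at the oxime α-carbon) | O/N=C/[C@@H](C(C)C)[C@H]1C=C(CC(=O)C[C@@H](C)C/C=C/C(C)=C)C(=O)O1 | intermediate
23 | (Z)-N-hydroxyimidoyl chloride derived from 22 | O/N=C(\Cl)[C@@H](C(C)C)[C@H]1C=C(CC(=O)C[C@@H](C)C/C=C/C(C)=C)C(=O)O1 | intermediate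
24 | nitrile oxide derived from 23 | [O-][N+]#C[C@@H](C(C)C)[C@H]1C=C(CC(=O)C[C@@H](C)C/C=C/C(C)=C)C(=O)O1 | intermediate
25 | isoxazoline-bridged macrocycle: target skeleton with C14 and C12 as C3 and C5 of a 4,5-dihydroisoxazole (C14=N–O–C12), butenolide, C6 ketone and 10E alkene in place; 1R,2R,8S,12S | C12=NO[C@@](C)(C1)/C=C/C[C@H](C)CC(=O)CC3=C[C@@H](OC3=O)[C@@H]2C(C)C | intermediate
26 | (1S,2R,8S,12S,10E)-12-hydroxy-6,14-dioxocembra-3,10-dien-18,2-olide | O=C1C[C@](C)(O)/C=C/C[C@H](C)CC(=O)CC2=C[C@@H](OC2=O)[C@@H]1C(C)C | intermediate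
27 | (1R,2R,8S,12S,14S,10E)-12,14-dihydroxy-6-oxocembra-3,10-dien-18,2-olide | O[C@H]1C[C@](C)(O)/C=C/C[C@H](C)CC(=O)CC2=C[C@@H](OC2=O)[C@@H]1C(C)C | intermediate
28 | (1R,2R,8S,12S,14S,10E)-14-acetoxy-12-hydroxy-6-oxocembra-3,10-dien-18,2-olide (CNP0200490.2) | CC(=O)O[C@H]1C[C@](C)(O)/C=C/C[C@H](C)CC(=O)CC2=C[C@@H](OC2=O)[C@@H]1C(C)C | target

**Step count.** Total: 18 steps. Longest linear sequence: 16 steps (steps 1–4 and 7–18); steps 5 and 6 form the second branch.

**Steps most likely to fail**

Step 15. The two faces of the C12=C13 bond may not be discriminated well enough in the unbiased macrocyclic transition state, or dimerisation of the nitrile oxide may outrun ring closure. The fallback replaces the diene by an allylic alcohol that directs the dipole and forms the C10=C11 alkene only after ring closure; it sets out from aldehyde 16 and returns at 25. The asymmetric variant of the Nozaki–Hiyama–Kishi reaction (CrCl2, NiCl2, a chiral oxazoline–sulfonamide ligand, 2-bromopropene 17), or chromatographic separation of the epimers of 18, would give the (11S)-allylic alcohol F1. HF·pyridine would give the diol F2, and TEMPO/PhI(OAc)2 would oxidise only its primary hydroxyl to the hydroxy aldehyde F3. NH2OH·HCl/NaOAc would give the hydroxy oxime F4, and tBuOCl at −78 °C the hydroximoyl chloride F5. Slow addition of F5 to iPrOMgBr (from EtMgBr and iPrOH) in CH2Cl2 at high dilution would generate the hydroxy nitrile oxide F6 as its magnesium alkoxide. The magnesium bridges the C11 alkoxide and the dipole oxygen and delivers the dipole to the alkene face syn to the C11–O bond (allylic hydrogen eclipsing the alkene), which for 11S should give the (11S,12S)-hydroxy isoxazoline F7. Dehydration of F7 with Martin sulfurane, which can only take a C10 hydrogen, would return 25.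

Step 17. The tertiary C12 hydroxyl may bind boron poorly, and the macrocycle may not allow the chair needed for intramolecular hydride delivery, so that the 14R epimer forms or the ketone is not reduced. The fallback sets out from 26 and returns at 28. A syn-selective reduction through a six-membered boron chelate (catecholborane, THF, −10 °C) would give the 12,14-syn diol F9. A Mitsunobu reaction with acetic acid (PPh3, DIAD, AcOH, toluene) would then invert C14 and install the acetate in one operation, giving 28 directly.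

Step 11. The sulfamate nitrogen may attack C13 with allylic transposition instead of clean syn elimination, or the Z-diene may form. The fallback sets out from 18 and returns at 19. Methyl chloroformate and pyridine would give the allylic methyl carbonate F8. Pd(PPh3)4 (zerovalent palladium) in refluxing THF would ionise it to a π-allyl complex of divalent palladium spanning C11–C13, and β-hydride elimination at C10 would give the E-diene 19.

Further compounds
F1 | step 15 | (5R)-5-[(2R)-1-{[tert-butyl(dimethyl)silyl]oxy}-3-methylbutan-2-yl]-3-[(4S,7S)-7-hydroxy-4,8-dimethyl-2-oxonon-8-en-1-yl]furan-2(5H)-one (11S epimer of 18) | CC(C)(C)[Si](C)(C)OC[C@@H](C(C)C)[C@H]1C=C(CC(=O)C[C@@H](C)CC[C@H](O)C(C)=C)C(=O)O1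
F2 | step 15 | (5R)-5-[(2R)-1-hydroxy-3-methylbutan-2-yl]-3-[(4S,7S)-7-hydroxy-4,8-dimethyl-2-oxonon-8-en-1-yl]furan-2(5H)-one | OC[C@@H](C(C)C)[C@H]1C=C(CC(=O)C[C@@H](C)CC[C@H](O)C(C)=C)C(=O)O1
F3 | step 15 | (2S)-2-{(2R)-4-[(4S,7S)-7-hydroxy-4,8-dimethyl-2-oxonon-8-en-1-yl]-5-oxo-2,5-dihydrofuran-2-yl}-3-methylbutanal | O=C[C@@H](C(C)C)[C@H]1C=C(CC(=O)C[C@@H](C)CC[C@H](O)C(C)=C)C(=O)O1
F4 | step 15 | (E)-oxime of F3 | O/N=C/[C@@H](C(C)C)[C@H]1C=C(CC(=O)C[C@@H](C)CC[C@H](O)C(C)=C)C(=O)O1
F5 | step 15 | (Z)-N-hydroxyimidoyl chloride derived from F4 | O/N=C(\Cl)[C@@H](C(C)C)[C@H]1C=C(CC(=O)C[C@@H](C)CC[C@H](O)C(C)=C)C(=O)O1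
F6 | step 15 | hydroxy nitrile oxide derived from F5 | [O-][N+]#C[C@@H](C(C)C)[C@H]1C=C(CC(=O)C[C@@H](C)CC[C@H](O)C(C)=C)C(=O)O1
F7 | step 15 | (11S,12S)-11-hydroxy-10,11-dihydro analogue of 25 | C12=NO[C@@](C)(C1)[C@@H](O)CC[C@H](C)CC(=O)CC3=C[C@@H](OC3=O)[C@@H]2C(C)C
F8 | step 11 | methyl carbonate of allylic alcohol 18 | CC(C)(C)[Si](C)(C)OC[C@@H](C(C)C)[C@H]1C=C(CC(=O)C[C@@H](C)CCC(OC(=O)OC)C(C)=C)C(=O)O1
F9 | step 17 | (1R,2R,8S,12S,14R,10E)-12,14-dihydroxy-6-oxocembra-3,10-dien-18,2-olide (14-epimer of 27) | O[C@@H]1C[C@](C)(O)/C=C/C[C@H](C)CC(=O)CC2=C[C@@H](OC2=O)[C@@H]1C(C)C
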